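**Retrosynthetic overview**
1. Last bond: C3 of the pyranone (ring C) to C6 of the chromene, by Suzuki coupling of 3-iodo-7-methoxychromone with the chromen-6-yl pinacol boronate.
2. Pyran ring (ring D) on ring B: one operation from an ortho-silylaryl triflate and 3-methylbut-2-enal. The aryne undergoes [2+2] addition with the aldehyde C=O, the benzoxete opens to an ortho-quinone methide, and oxa-6π electrocyclisation closes the ring at O1–C2(CH3)2.
3. Enabling feature: ring D is fused to ring B at two neighbouring carbons, C8a (bearing O1) and C4a (bearing C4), and C4a lies next to the C5 methoxy carbon. The two fusion carbons are the two ends of an aryne, the chain O1, C4, C3, C2(CH3)2 is 3-methylbut-2-enal, and the methoxy group beside the triple bond decides that oxygen goes to C8a.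
4. Aryne precursor: 4-bromo-3-methoxyphenol, carbamate-directed silylation of the carbon between the two oxygens, then triflation; the bromine becomes the boron handle after the key step.
5. Ring order: ring B purchased, then ring D (key step); ring C built on ring A separately (enaminone iodocyclisation); then union of the two halves.

Key step: step 5

Remark on the chemistry: the target has no stereocentre, and its only stereo element, the cis C3=C4 bond of the pyran ring, is fixed by the ring; LiN(i-Pr)2 and n-BuLi are taken as purchased solutions.

**Step 1**
Reactants: 1 4-bromo-3-methoxyphenol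
Product: 2 4-bromo-3-methoxyphenyl N,N-diethylcarbamate
Conditions: Et2NCOCl (1.2 equiv), K2CO3 (2 equiv), MeCN, reflux
Reagents that add atoms: N,N-diethylcarbamoyl chloride, CCN(CC)C(=O)Cl
Why: O-Carbamoylation of the phenoxide (nucleophilic acyl substitution) is a standard reaction and installs the diethylcarbamate as the directing group for the next step.

**Step 2**
Reactants: 2 4-bromo-3-methoxyphenyl N,N-diethylcarbamate
Product: 4 4-bromo-3-methoxy-2-(trimethylsilyl)phenyl N,N-diethylcarbamate, via aryllithium 3 (not isolated)
Conditions: LiN(i-Pr)2 (1.3 equiv), TMSCl (2 equiv, present from the start), THF, −78 °C to rt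
Reagents that add atoms: chlorotrimethylsilane, C[Si](C)(C)Cl
Why: Directed ortho metalation with in situ silyl trapping: the only C–H flanked by two directing groups (carbamate and methoxy) is removed by the lithium amide, which does not undergo bromine–lithium exchange, and the silyl chloride already present should capture aryllithium 3 before anionic ortho-Fries rearrangement can set in.

**Step 3**
Reactants: 4 4-bromo-3-methoxy-2-(trimethylsilyl)phenyl N,N-diethylcarbamate
Product: 5 4-bromo-3-methoxy-2-(trimethylsilyl)phenol
Conditions: LiAlH4 (2 equiv), THF, 0 °C to rt; aq. potassium sodium tartrate work-up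
Reagents that add atoms: none
Why: Hydride reduction of an aryl carbamate expels the aryloxide after the first addition to C=O, neither the aryl bromide nor the aryl silane should react with LiAlH4 at or below room temperature, and the non-acidic tartrate work-up avoids protodesilylation.

**Step 4**
Reactants: 5 4-bromo-3-methoxy-2-(trimethylsilyl)phenol
Product: 6 4-bromo-3-methoxy-2-(trimethylsilyl)phenyl trifluoromethanesulfonate
Conditions: Tf2O (1.2 equiv), pyridine (2 equiv), CH2Cl2, 0 °C
Reagents that add atoms: trifluoromethanesulfonic anhydride, O=S(=O)(OS(=O)(=O)C(F)(F)F)C(F)(F)F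
Why: O-Triflation of the phenol with the anhydride and pyridine is the standard last step in the preparation of ortho-silylaryl triflates and should touch nothing else in the molecule.

**Step 5**
Reactants: 6 4-bromo-3-methoxy-2-(trimethylsilyl)phenyl trifluoromethanesulfonate; 7 3-methylbut-2-enal (3 equiv)
Product: 11 6-bromo-5-methoxy-2,2-dimethyl-2H-chromene, via aryne 8 (not isolated), via benzoxete 9 (not isolated), via ortho-quinone methide 10 (not isolated)
Conditions: CsF (3 equiv), MeCN, rt then 50 °C
Reagents that add atoms: none
Why: Fluoride removes the silyl group and the aryl anion expels triflate to give aryne 8; the carbonyl oxygen of 7 adds to the aryne carbon remote from the methoxy group, and the aryl anion so formed, which sits beside the methoxy group, closes onto the oxocarbenium carbon to give benzoxete 9 (stepwise polar [2+2], four-membered ring), whose strain drives a 4π electrocyclic ring opening to ortho-quinone methide 10. The 1-oxatriene O=C–C=CH–CH=C(CH3)2 of 10 then closes the pyran ring by a thermal disrotatory oxa-6π electrocyclisation that forms the O–C(CH3)2 bond and restores the aromatic sextet. The closest known reaction type is the fluoride-induced annulation of arynes from ortho-silylaryl triflates with α,β-unsaturated aldehydes to 2H-chromenes, and 10 is the same kind of intermediate that closes in the thermal aryl propargyl ether to chromene rearrangement. No stereocentre is formed, because the new sp3 carbon carries two methyl groups; the stereocentre of transient 9 is racemic and is lost on ring opening. The selectivity that matters is the orientation of the addition to the aryne, and it is secured by the inductively withdrawing methoxy group beside the triple bond (the distal carbon is the more electrophilic one and the charge develops next to oxygen), reinforced by bromine para to the attacked carbon, so that oxygen ends on C8a and the carbonyl carbon on C4a. Capture of 10 by a second aldehyde or aryne should be outrun by the intramolecular closure, for which the Z geometry is favoured because the E isomer would press the side chain against the methoxy group.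

**Step 6**
Reactants: 11 6-bromo-5-methoxy-2,2-dimethyl-2H-chromene
Product: 13 2-(5-methoxy-2,2-dimethyl-2H-chromen-6-yl)-4,4,5,5-tetramethyl-1,3,2-dioxaborolane, via aryllithium 12 (not isolated)
Conditions: n-BuLi (1.1 equiv), THF, −78 °C; then i-PrOBpin (1.3 equiv), −78 °C to rt; aq. work-up
Reagents that add atoms: 2-isopropoxy-4,4,5,5-tetramethyl-1,3,2-dioxaborolane, CC(C)OB1OC(C)(C)C(C)(C)O1
Why: Bromine–lithium exchange at −78 °C is faster than any attack on the chromene or the ethers, and the aryllithium adds to the borate, which loses isopropoxide to give the pinacol boronate (borylation by halogen–metal exchange).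

**Step 7**
Reactants: 14 1-(2-hydroxy-4-methoxyphenyl)ethan-1-one (paeonol)
Product: 15 (E)-3-(dimethylamino)-1-(2-hydroxy-4-methoxyphenyl)prop-2-en-1-one
Conditions: Me2NCH(OMe)2 (2 equiv), toluene, 95 °C
Reagents that add atoms: N,N-dimethylformamide dimethyl acetal, COC(OC)N(C)C
Why: Condensation of the methyl ketone with the amide acetal (enaminone formation) proceeds at the only enolisable position and should give the conjugated E isomer, which is the thermodynamic one.

**Step 8**
Reactants: 15 (E)-3-(dimethylamino)-1-(2-hydroxy-4-methoxyphenyl)prop-2-en-1-one
Product: 16 3-iodo-7-methoxy-4H-chromen-4-one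
Conditions: I2 (1.5 equiv), CHCl3, rt; aq. Na2S2O3 wash
Reagents that add atoms: iodine, II
Why: Iodocyclisation of the enaminone: iodination at the α-carbon, 6-endo-trig addition of the phenol oxygen to the iminium carbon and loss of dimethylamine should give the 3-iodochromone directly.

**Step 9**
Reactants: 13 2-(5-methoxy-2,2-dimethyl-2H-chromen-6-yl)-4,4,5,5-tetramethyl-1,3,2-dioxaborolane; 16 3-iodo-7-methoxy-4H-chromen-4-one
Product: 17 7-methoxy-3-(5-methoxy-2,2-dimethyl-2H-chromen-6-yl)-4H-chromen-4-one
Conditions: PdCl2(dppf) (5 mol %), Na2CO3 (2 M aq., 3 equiv), DME, 80 °C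
Reagents that add atoms: none
Why: Suzuki–Miyaura coupling: zerovalent palladium inserts readily into the C–I bond of the vinylogous ester, the carbonate-activated boronate transmetalates, and reductive elimination forms the C3–aryl bond without touching the chromene alkene; no stereocentre is present.

**Compound list**
1 | 4-bromo-3-methoxyphenol | COc1cc(O)ccc1Br | starting material
2 | 4-bromo-3-methoxyphenyl N,N-diethylcarbamate | CCN(CC)C(=O)Oc1ccc(Br)c(OC)c1 | intermediate
3 | [3-bromo-6-(diethylcarbamoyloxy)-2-methoxyphenyl]lithium (not isolated) | CCN(CC)C(=O)Oc1ccc(Br)c(OC)c1[Li] | intermediate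
4 | 4-bromo-3-methoxy-2-(trimethylsilyl)phenyl N,N-diethylcarbamate | CCN(CC)C(=O)Oc1ccc(Br)c(OC)c1[Si](C)(C)C | intermediate
5 | 4-bromo-3-methoxy-2-(trimethylsilyl)phenol | COc1c(Br)ccc(O)c1[Si](C)(C)C | intermediate
6 | 4-bromo-3-methoxy-2-(trimethylsilyl)phenyl trifluoromethanesulfonate | COc1c(Br)ccc(OS(=O)(=O)C(F)(F)F)c1[Si](C)(C)C | intermediate
7 | 3-methylbut-2-enal | CC(C)=CC=O | starting material
8 | 4-bromo-3-methoxybenzyne (4-bromo-3-methoxy-1,2-didehydrobenzene, not isolated) | COC1=C(Br)C=CC#C1 | intermediate
9 | 4-bromo-3-methoxy-2-(2-methylprop-1-en-1-yl)-2H-benzo[b]oxete (racemic, not isolated) | COc1c(Br)ccc2OC(C=C(C)C)c12 | intermediate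
10 | (6Z)-4-bromo-5-methoxy-6-(3-methylbut-2-en-1-ylidene)cyclohexa-2,4-dien-1-one (not isolated) | O=C1C=CC(Br)=C(OC)/C1=C/C=C(C)C | intermediate
11 | 6-bromo-5-methoxy-2,2-dimethyl-2H-chromene | COc1c(Br)ccc2OC(C)(C)C=Cc12 | intermediate
12 | (5-methoxy-2,2-dimethyl-2H-chromen-6-yl)lithium (not isolated) | COc1c([Li])ccc2OC(C)(C)C=Cc12 | intermediate
13 | 2-(5-methoxy-2,2-dimethyl-2H-chromen-6-yl)-4,4,5,5-tetramethyl-1,3,2-dioxaborolane | COc1c(B3OC(C)(C)C(C)(C)O3)ccc2OC(C)(C)C=Cc12 | intermediate
14 | 1-(2-hydroxy-4-methoxyphenyl)ethan-1-one | COc1ccc(C(C)=O)c(O)c1 | starting material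
15 | (E)-3-(dimethylamino)-1-(2-hydroxy-4-methoxyphenyl)prop-2-en-1-one | COc1ccc(C(=O)/C=C/N(C)C)c(O)c1 | intermediate
16 | 3-iodo-7-methoxy-4H-chromen-4-one | COc1ccc2c(=O)c(I)coc2c1 | intermediate
17 | 7-methoxy-3-(5-methoxy-2,2-dimethyl-2H-chromen-6-yl)-4H-chromen-4-one | COc1ccc2c(=O)c(-c3ccc4c(c3OC)C=CC(C)(C)O4)coc2c1 | target

**Step count**
Total: 9 steps. Longest linear sequence: 7 steps (steps 1 to 6, then step 9); steps 7 and 8 form the second branch.

**Steps most likely to fail**

Step 5. What may go wrong: fluoride-induced self-condensation of the enolisable enal, or capture of the aryne or of the quinone methide by a second partner, so that the cascade stalls before the electrocyclisation. Fallback: the aryne is kept, the trap is changed and the ring is closed stepwise. It sets out from 6 and comes back to the route at 11. With CsF in DMF as solvent, aryne 8 is expected to insert into the formyl C=O of the solvent with the same orientation to give the benzoxete aminal 4-bromo-3-methoxy-N,N-dimethyl-2H-benzo[b]oxet-2-amine F1 (not isolated), which aqueous work-up should hydrolyse to 3-bromo-6-hydroxy-2-methoxybenzaldehyde F2. Addition of (2-methylprop-1-en-1-yl)magnesium bromide (2.5 equiv, THF, 0 °C) should give the diol 4-bromo-2-(1-hydroxy-3-methylbut-2-en-1-yl)-3-methoxyphenol F3 (racemic). Warming with a trace of pyridinium p-toluenesulfonate in toluene at 80 °C should dehydrate it to quinone methide 10, which closes to 11 as in the main route.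

Step 2. What may go wrong: slow transfer of the silyl group to the carbanion flanked by the carbamate and methoxy groups, so that anionic ortho-Fries rearrangement or attack of the amide base next to bromine takes over. Fallback: the same position is used for C–C instead of C–Si bond formation and the aryne is given up. It sets out from 2 and comes back to the route at 11. Aryllithium 3 is formed with LiN(i-Pr)2 alone (THF, −78 °C) and trapped with the small, fast electrophile 7 to give, after a cold quench, 4-bromo-2-(1-hydroxy-3-methylbut-2-en-1-yl)-3-methoxyphenyl N,N-diethylcarbamate F4 (racemic). NaH (THF, 0 to 60 °C) should then move the carbamoyl group from the phenol oxygen to the alkoxide through a six-membered transition state to give 1-(3-bromo-6-hydroxy-2-methoxyphenyl)-3-methylbut-2-en-1-yl N,N-diethylcarbamate F5 (as its phenoxide, not isolated). The phenoxide expels diethylcarbamate from the benzylic and allylic position to give 10, which closes to 11.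

Step 9. What may go wrong: protodeboronation of the electron-rich ortho-methoxy boronate and opening of the pyranone ring by aqueous base before transmetalation. Fallback: a base-free, anhydrous organozinc coupling that bypasses the boronate. It sets out from 11 and comes back to the route at 17. Aryllithium 12 (n-BuLi, THF, −78 °C) is transmetalated with ZnCl2 to chloro(5-methoxy-2,2-dimethyl-2H-chromen-6-yl)zinc F6 (not isolated), which is coupled with 16 under Negishi conditions (Pd(PPh3)4, THF, 50 °C).

**Further compounds**
F1 | step 5 | 4-bromo-3-methoxy-N,N-dimethyl-2H-benzo[b]oxet-2-amine (racemic, not isolated) | CN(C)C1Oc2ccc(Br)c(OC)c12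
F2 | step 5 | 3-bromo-6-hydroxy-2-methoxybenzaldehyde | COc1c(Br)ccc(O)c1C=O
F3 | step 5 | 4-bromo-2-(1-hydroxy-3-methylbut-2-en-1-yl)-3-methoxyphenol (racemic) | COc1c(Br)ccc(O)c1C(O)C=C(C)C
F4 | step 2 | 4-bromo-2-(1-hydroxy-3-methylbut-2-en-1-yl)-3-methoxyphenyl N,N-diethylcarbamate (racemic) | CCN(CC)C(=O)Oc1ccc(Br)c(OC)c1C(O)C=C(C)C
F5 | step 2 | 1-(3-bromo-6-hydroxy-2-methoxyphenyl)-3-methylbut-2-en-1-yl N,N-diethylcarbamate (racemic, not isolated) | CCN(CC)C(=O)OC(C=C(C)C)c1c(O)ccc(Br)c1OC
F6 | step 9 | chloro(5-methoxy-2,2-dimethyl-2H-chromen-6-yl)zinc (not isolated) | COc1c([Zn]Cl)ccc2OC(C)(C)C=Cc12
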